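Acredinone A is cut at the indenone C1–C2 and C2=C3 bonds, which exposes two copies of one arene: the indenone benzo ring (C3a, C4–OH, C5–H, C6–CH3, C7–OCH3, C7a) and the benzoyl-bearing ring on C2 are the same 4-methoxy-5-methylphenol with two adjacent carbon arms. A Dötz benzannulation builds this ring in one operation from (CO)5Cr=C(OCH3)C(CH3)=CH2, one CO ligand and an internal alkyne, with OH and OCH3 differentiated from the start. The alkyne carries a THP-protected CH2O arm and the TBS-protected carbinol of 2,6-dimethoxybenzaldehyde. Keto ester and keto phosphonate halves are later joined by acylation and Horner–Wadsworth–Emmons closure.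

Key step: step 4

Remark: the target has no stereocentre; the carbinol carbon made in step 2 and the THP acetal carbon are formed without control (racemic material, diastereomer mixtures from 9 to 14), both are gone after step 8, and the SMILES therefore carry no stereodescriptors.

Step 1
Reactants: 1 2-bromopropene; 2 chromium hexacarbonyl Cr(CO)6
Product: 5 pentacarbonyl[methoxy(prop-1-en-2-yl)carbene]chromium (CO)5Cr=C(OCH3)C(CH3)=CH2, via isopropenyllithium CH2=C(CH3)Li 3 (not isolated), via lithium acylchromate Li[(CO)5CrC(O)C(CH3)=CH2] 4 (not isolated)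
Conditions: t-BuLi (2 equiv), Et2O, −78 °C; Cr(CO)6, Et2O, 0 °C → rt; Me3OBF4, CH2Cl2, 0 °C
Reagents that add atoms: trimethyloxonium tetrafluoroborate, C[O+](C)C.F[B-](F)(F)F
Why: Halogen–lithium exchange gives the vinyllithium, which adds to a CO ligand of Cr(CO)6, and O-methylation of the acylmetalate with a trialkyloxonium salt is the standard Fischer carbene synthesis.

Step 2
Reactants: 6 2-(prop-2-yn-1-yloxy)tetrahydro-2H-pyran (propargyl THP ether; racemic); 7 2,6-dimethoxybenzaldehyde
Product: 9 1-(2,6-dimethoxyphenyl)-4-(tetrahydro-2H-pyran-2-yloxy)but-2-yn-1-ol (racemic; diastereomer mixture), via lithium acetylide LiC≡CCH2OTHP 8 (not isolated)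
Conditions: n-BuLi, THF, −78 °C; then 7, −78 → 0 °C; H2O
Reagents that add atoms: none
Why: 1,2-Addition of a lithium acetylide to a non-enolisable aryl aldehyde, with the carbinol centre formed without control because it is later oxidised; the THP acetal is chosen for the primary oxygen so that this arm can later be freed by mild acid while a phenolic MOM ether stays in place.

Step 3
Reactants: 9 1-(2,6-dimethoxyphenyl)-4-(tetrahydro-2H-pyran-2-yloxy)but-2-yn-1-ol
Product: 10 tert-butyl{[1-(2,6-dimethoxyphenyl)-4-(tetrahydro-2H-pyran-2-yloxy)but-2-yn-1-yl]oxy}dimethylsilane (racemic; diastereomer mixture)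
Conditions: TBSCl, imidazole, DMAP (cat.), DMF, rt
Reagents that add atoms: tert-butyldimethylsilyl chloride, CC(C)(C)[Si](C)(C)Cl
Why: Standard silylation of a secondary propargylic alcohol with a silyl chloride and imidazole; the TBS ether masks the carbinol during the benzannulation and is later removable by fluoride without touching either acetal.

Step 4
Reactants: 5 pentacarbonyl[methoxy(prop-1-en-2-yl)carbene]chromium; 10 silyl-protected alkyne
Product: 12 2-{[tert-butyl(dimethyl)silyl]oxy(2,6-dimethoxyphenyl)methyl}-4-methoxy-5-methyl-3-[(tetrahydro-2H-pyran-2-yloxy)methyl]phenol (racemic; diastereomer mixture), via Cr(CO)3 arene complex 11 (not isolated)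
Conditions: 5 (1.5 equiv), THF (0.2 M), 55 °C, Ar; then air, EtOAc, rt
Reagents that add atoms: none
Why: This is a Dötz benzannulation of an alkenyl(alkoxy)carbene complex with an internal alkyne, a well-established reaction class: thermal loss of one CO opens a site on chromium, the alkyne inserts into the Cr=C bond to give a vinylcarbene, a CO ligand inserts to give a chromium-bound dienylketene, and tautomerisation of the resulting cyclohexadienone gives the phenol, which air releases from zerovalent chromium. The one new ring is closed by a thermal disrotatory 6π-electrocyclisation of that dienylketene, in which the carbene carbon becomes C–OCH3, the inserted CO becomes C–OH, the isopropenyl unit supplies C–CH3 and C–H, and the two alkyne carbons become the neighbouring carbon-bearing positions. No stereocentre is created and the racemic carbinol carbon of 10 is not touched. The step needs regioselective alkyne insertion with the larger alkyne substituent next to the CO-derived carbon; the branched silyloxy(2,6-dimethoxyphenyl)methyl group is far bulkier than the CH2OTHP group and should therefore end up ortho to the phenol OH. Phenol formation over cyclobutenone or five-membered-ring products is favoured by the alkenyl carbene, the coordinating solvent and the moderate temperature.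

Step 5
Reactants: 12 benzannulation phenol
Product: 13 tert-butyl{(2,6-dimethoxyphenyl)[3-methoxy-6-(methoxymethoxy)-4-methyl-2-[(tetrahydro-2H-pyran-2-yloxy)methyl]phenyl]methoxy}dimethylsilane (racemic; diastereomer mixture)
Conditions: MOMCl, iPr2NEt, Bu4NI (cat.), CH2Cl2, 0 → 40 °C
Reagents that add atoms: chloromethyl methyl ether, COCCl
Why: Williamson-type O-alkylation of the phenol under mild amine-base conditions, which keep the phenoxide concentration low and so avoid loss of the benzylic silyloxy group; the MOM acetal survives fluoride, oxidants, strong base and the mild acid used on the THP group.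

Step 6
Reactants: 13 MOM-protected silyl ether
Product: 14 (2,6-dimethoxyphenyl){3-methoxy-6-(methoxymethoxy)-4-methyl-2-[(tetrahydro-2H-pyran-2-yloxy)methyl]phenyl}methanol (racemic; diastereomer mixture)
Conditions: Bu4NF, THF, 0 → 40 °C
Reagents that add atoms: none
Why: Fluoride-induced cleavage of the Si–O bond is the standard silyl ether deprotection, and its basic medium avoids ionisation of the electron-rich diarylmethyl position while leaving both acetals intact.

Step 7
Reactants: 14 diaryl carbinol
Product: 15 (2,6-dimethoxyphenyl){3-methoxy-6-(methoxymethoxy)-4-methyl-2-[(tetrahydro-2H-pyran-2-yloxy)methyl]phenyl}methanone (racemic at the acetal carbon)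
Conditions: Dess–Martin periodinane, NaHCO3, CH2Cl2, rt
Reagents that add atoms: none
Why: Dess–Martin oxidation converts the hindered secondary diaryl carbinol into the diaryl ketone and removes the carbinol stereocentre, with the bicarbonate buffer protecting the THP acetal from the acetic acid released.

Step 8
Reactants: 15 keto THP ether
Product: 16 (2,6-dimethoxyphenyl)[2-(hydroxymethyl)-3-methoxy-6-(methoxymethoxy)-4-methylphenyl]methanone
Conditions: AcOH/THF/H2O (4:2:1), 45 °C
Reagents that add atoms: none
Why: Acid-catalysed hydrolysis of the THP acetal, which is much more labile than the aryl MOM acetal, in an aqueous medium that cannot trap the hydroxy ketone as a mixed cyclic ketal.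

Step 9
Reactants: 16 keto alcohol
Product: 17 2-(2,6-dimethoxybenzoyl)-6-methoxy-3-(methoxymethoxy)-5-methylbenzaldehyde
Conditions: Dess–Martin periodinane, NaHCO3, CH2Cl2, rt
Reagents that add atoms: none
Why: Dess–Martin oxidation of a primary benzylic alcohol stops cleanly at the aldehyde, and any ring hemiketal form of 16 is in equilibrium with the open alcohol that is consumed.

Step 10
Reactants: 17 keto aldehyde
Product: 18 2-(2,6-dimethoxybenzoyl)-6-methoxy-3-(methoxymethoxy)-5-methylbenzoic acid
Conditions: NaClO2, NaH2PO4, 2-methyl-2-butene, t-BuOH/H2O, rt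
Reagents that add atoms: sodium chlorite, [Na+].[O-]Cl=O
Why: Pinnick oxidation tolerates hindered aryl aldehydes, and the alkene scavenger removes hypochlorous acid so that the electron-rich rings are not chlorinated.

Step 11
Reactants: 18 keto acid
Product: 19 methyl 2-(2,6-dimethoxybenzoyl)-6-methoxy-3-(methoxymethoxy)-5-methylbenzoate
Conditions: MeI, K2CO3, DMF, rt
Reagents that add atoms: iodomethane, CI
Why: SN2 O-alkylation of the carboxylate gives the open-chain methyl ester, not the pseudo ester that acid-catalysed esterification of a 2-aroylbenzoic acid can give.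

Step 12
Reactants: 16 keto alcohol
Product: 20 [2-(bromomethyl)-3-methoxy-6-(methoxymethoxy)-4-methylphenyl](2,6-dimethoxyphenyl)methanone
Conditions: CBr4, PPh3, CH2Cl2, 0 °C
Reagents that add atoms: carbon tetrabromide, BrC(Br)(Br)Br
Why: The Appel reaction converts the primary benzylic alcohol into the bromide under near-neutral conditions that leave the MOM acetal and the ketone alone.

Step 13
Reactants: 20 benzylic bromide
Product: 21 dimethyl [2-(2,6-dimethoxybenzoyl)-6-methoxy-3-(methoxymethoxy)-5-methylbenzyl]phosphonate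
Conditions: P(OMe)3, toluene, 110 °C
Reagents that add atoms: trimethyl phosphite, COP(OC)OC
Why: Michaelis–Arbuzov reaction of a reactive benzylic bromide with a trialkyl phosphite, the doubly flanked diaryl ketone being too hindered to interfere.

Step 14
Reactants: 19 keto ester; 21 keto phosphonate
Product: 23 3-(2,6-dimethoxyphenyl)-2-[2-(2,6-dimethoxybenzoyl)-6-methoxy-3-(methoxymethoxy)-5-methylphenyl]-7-methoxy-4-(methoxymethoxy)-6-methyl-1H-inden-1-one, via β-keto phosphonate 22 (not isolated)
Conditions: LiN(SiMe3)2 (3 equiv), THF, −78 °C → rt, then 60 °C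
Reagents that add atoms: none
Why: Acylation of the lithiated benzylic phosphonate by the non-enolisable ester gives the β-keto phosphonate, whose anion closes the five-membered ring by intramolecular Horner–Wadsworth–Emmons olefination of the neighbouring diaryl ketone; the extra base covers the more acidic β-keto phosphonate and cannot enolise either partner.

Step 15
Reactants: 23 bis-MOM ether of acredinone A
Product: 24 acredinone A
Conditions: HCl (3 M), MeOH, 50 °C
Reagents that add atoms: none
Why: Acid-catalysed acetal exchange removes both aryl MOM groups, while the aryl methyl ethers, the diaryl ketone and the indenone are stable to dilute HCl in methanol.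

Compound list
1 | 2-bromopropene | C=C(C)Br | starting material
2 | chromium hexacarbonyl Cr(CO)6 | [C-]#[O+].[C-]#[O+].[C-]#[O+].[C-]#[O+].[C-]#[O+].[C-]#[O+].[Cr] | starting material
3 | isopropenyllithium CH2=C(CH3)Li | [Li]C(C)=C | intermediate
4 | lithium pentacarbonyl(2-methylprop-2-enoyl)chromate Li[(CO)5CrC(O)C(CH3)=CH2] | [Li+].[O-]C(=[Cr])C(C)=C.[C-]#[O+].[C-]#[O+].[C-]#[O+].[C-]#[O+].[C-]#[O+] | intermediate
5 | pentacarbonyl[methoxy(prop-1-en-2-yl)carbene]chromium (CO)5Cr=C(OCH3)C(CH3)=CH2 | COC(=[Cr])C(C)=C.[C-]#[O+].[C-]#[O+].[C-]#[O+].[C-]#[O+].[C-]#[O+] | intermediate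
6 | 2-(prop-2-yn-1-yloxy)tetrahydro-2H-pyran (racemic) | C#CCOC1CCCCO1 | starting material
7 | 2,6-dimethoxybenzaldehyde | COc1cccc(OC)c1C=O | starting material
8 | lithium acetylide of 6, LiC≡CCH2OTHP | [Li]C#CCOC1CCCCO1 | intermediate
9 | 1-(2,6-dimethoxyphenyl)-4-(tetrahydro-2H-pyran-2-yloxy)but-2-yn-1-ol (racemic; diastereomer mixture) | OC(C#CCOC1CCCCO1)c1c(OC)cccc1OC | intermediate
10 | tert-butyl{[1-(2,6-dimethoxyphenyl)-4-(tetrahydro-2H-pyran-2-yloxy)but-2-yn-1-yl]oxy}dimethylsilane (racemic; diastereomer mixture) | CC(C)(C)[Si](C)(C)OC(C#CCOC1CCCCO1)c1c(OC)cccc1OC | intermediate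
11 | Cr(CO)3 arene complex of phenol 12 | COc1c(C)cc(O)c(C(O[Si](C)(C)C(C)(C)C)c2c(OC)cccc2OC)c1COC1CCCCO1.[Cr].[C-]#[O+].[C-]#[O+].[C-]#[O+] | intermediate
12 | 2-{[tert-butyl(dimethyl)silyl]oxy(2,6-dimethoxyphenyl)methyl}-4-methoxy-5-methyl-3-[(tetrahydro-2H-pyran-2-yloxy)methyl]phenol (racemic; diastereomer mixture) | COc1c(C)cc(O)c(C(O[Si](C)(C)C(C)(C)C)c2c(OC)cccc2OC)c1COC1CCCCO1 | intermediate
13 | tert-butyl{(2,6-dimethoxyphenyl)[3-methoxy-6-(methoxymethoxy)-4-methyl-2-[(tetrahydro-2H-pyran-2-yloxy)methyl]phenyl]methoxy}dimethylsilane (racemic; diastereomer mixture) | COCOc1cc(C)c(OC)c(COC2CCCCO2)c1C(O[Si](C)(C)C(C)(C)C)c1c(OC)cccc1OC | intermediate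
14 | (2,6-dimethoxyphenyl){3-methoxy-6-(methoxymethoxy)-4-methyl-2-[(tetrahydro-2H-pyran-2-yloxy)methyl]phenyl}methanol (racemic; diastereomer mixture) | COCOc1cc(C)c(OC)c(COC2CCCCO2)c1C(O)c1c(OC)cccc1OC | intermediate
15 | (2,6-dimethoxyphenyl){3-methoxy-6-(methoxymethoxy)-4-methyl-2-[(tetrahydro-2H-pyran-2-yloxy)methyl]phenyl}methanone (racemic) | COCOc1cc(C)c(OC)c(COC2CCCCO2)c1C(=O)c1c(OC)cccc1OC | intermediate
16 | (2,6-dimethoxyphenyl)[2-(hydroxymethyl)-3-methoxy-6-(methoxymethoxy)-4-methylphenyl]methanone | COCOc1cc(C)c(OC)c(CO)c1C(=O)c1c(OC)cccc1OC | intermediate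
17 | 2-(2,6-dimethoxybenzoyl)-6-methoxy-3-(methoxymethoxy)-5-methylbenzaldehyde | COCOc1cc(C)c(OC)c(C=O)c1C(=O)c1c(OC)cccc1OC | intermediate
18 | 2-(2,6-dimethoxybenzoyl)-6-methoxy-3-(methoxymethoxy)-5-methylbenzoic acid | COCOc1cc(C)c(OC)c(C(=O)O)c1C(=O)c1c(OC)cccc1OC | intermediate
19 | methyl 2-(2,6-dimethoxybenzoyl)-6-methoxy-3-(methoxymethoxy)-5-methylbenzoate | COCOc1cc(C)c(OC)c(C(=O)OC)c1C(=O)c1c(OC)cccc1OC | intermediate
20 | [2-(bromomethyl)-3-methoxy-6-(methoxymethoxy)-4-methylphenyl](2,6-dimethoxyphenyl)methanone | COCOc1cc(C)c(OC)c(CBr)c1C(=O)c1c(OC)cccc1OC | intermediate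
21 | dimethyl [2-(2,6-dimethoxybenzoyl)-6-methoxy-3-(methoxymethoxy)-5-methylbenzyl]phosphonate | COCOc1cc(C)c(OC)c(CP(=O)(OC)OC)c1C(=O)c1c(OC)cccc1OC | intermediate
22 | dimethyl {1,2-bis[2-(2,6-dimethoxybenzoyl)-6-methoxy-3-(methoxymethoxy)-5-methylphenyl]-2-oxoethyl}phosphonate (racemic; present as its lithium enolate) | COCOc1cc(C)c(OC)c(C(C(=O)c2c(OC)c(C)cc(OCOC)c2C(=O)c2c(OC)cccc2OC)P(=O)(OC)OC)c1C(=O)c1c(OC)cccc1OC | intermediate
23 | 3-(2,6-dimethoxyphenyl)-2-[2-(2,6-dimethoxybenzoyl)-6-methoxy-3-(methoxymethoxy)-5-methylphenyl]-7-methoxy-4-(methoxymethoxy)-6-methyl-1H-inden-1-one | COCOc1cc(C)c(OC)c(C2=C(c3c(OC)cccc3OC)c3c(OCOC)cc(C)c(OC)c3C2=O)c1C(=O)c1c(OC)cccc1OC | intermediate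
24 | acredinone A, 3-(2,6-dimethoxyphenyl)-2-[2-(2,6-dimethoxybenzoyl)-3-hydroxy-6-methoxy-5-methylphenyl]-4-hydroxy-7-methoxy-6-methyl-1H-inden-1-one | COc1cccc(OC)c1C(=O)c1c(O)cc(C)c(OC)c1C1=C(c2c(OC)cccc2OC)c2c(O)cc(C)c(OC)c2C1=O | target

Total step count: 15. Longest linear sequence: 12 steps (steps 2 to 11, then 14 and 15, from 6 and 7).

Steps most likely to fail

Step 4. Alkyne insertion may be slow or poorly regioselective because the silyloxy(aryl)methyl arm is very bulky, so that carbene decomposition or formation of the regioisomeric phenol competes. The fallback keeps the benzannulation but uses a smaller alkyne and brings in the aryl group afterwards. It sets out from 6, which is treated with EtMgBr in THF and then heated with triethyl orthoformate to give the alkynyl acetal 2-[(4,4-diethoxybut-2-yn-1-yl)oxy]tetrahydro-2H-pyran F1. Benzannulation of this alkyne with 5 under the conditions of step 4 should give 2-(diethoxymethyl)-4-methoxy-5-methyl-3-[(tetrahydro-2H-pyran-2-yloxy)methyl]phenol F2, the branched acetal carbon still being the larger alkyne substituent. Hydrolysis on wet silica gel doped with oxalic acid should give 2-hydroxy-5-methoxy-4-methyl-6-[(tetrahydro-2H-pyran-2-yloxy)methyl]benzaldehyde F3, and MOMCl with iPr2NEt then gives 3-methoxy-6-(methoxymethoxy)-4-methyl-2-[(tetrahydro-2H-pyran-2-yloxy)methyl]benzaldehyde F4. Addition of 2,6-dimethoxyphenyllithium F5, made from 1,3-dimethoxybenzene and n-BuLi, comes back to the route at 14, so that steps 5 and 6 are not needed.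

Step 14. Attack of the congested phosphonate carbanion on the doubly ortho-substituted ester may stall, or the stabilised lithium enolate of the β-keto phosphonate may fail to close onto the shielded diaryl ketone. The fallback forms the carbon–carbon bond at the aldehyde oxidation level. It sets out from aldehyde 17 and phosphonate 21: deprotonation of 21 with LiN(SiMe3)2 in THF at −78 °C, addition to 17 and a cold quench should give the β-hydroxy phosphonate dimethyl {1,2-bis[2-(2,6-dimethoxybenzoyl)-6-methoxy-3-(methoxymethoxy)-5-methylphenyl]-2-hydroxyethyl}phosphonate F6 without olefination. Dess–Martin oxidation comes back to the route at 22, which is then isolated and cyclised to 23 with K2CO3 and 18-crown-6 in warm toluene. Steps 10 and 11 are then not needed.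

Step 8. The acid may also cleave the phenolic MOM acetal, or the freed hydroxy ketone may be diverted through its ring hemiketal by dehydration. The fallback cleaves both acetals on purpose and reprotects the phenol selectively. It sets out from 15: aqueous HCl in THF at 50 °C should give the keto diol (2,6-dimethoxyphenyl)[6-hydroxy-2-(hydroxymethyl)-3-methoxy-4-methylphenyl]methanone F7. MOMCl with K2CO3 in acetone then alkylates only the phenoxide and comes back to the route at 16.

Further compounds
F1 | step 4 | 2-[(4,4-diethoxybut-2-yn-1-yl)oxy]tetrahydro-2H-pyran | CCOC(OCC)C#CCOC1CCCCO1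
F2 | step 4 | 2-(diethoxymethyl)-4-methoxy-5-methyl-3-[(tetrahydro-2H-pyran-2-yloxy)methyl]phenol | CCOC(OCC)c1c(O)cc(C)c(OC)c1COC1CCCCO1
F3 | step 4 | 2-hydroxy-5-methoxy-4-methyl-6-[(tetrahydro-2H-pyran-2-yloxy)methyl]benzaldehyde | O=Cc1c(O)cc(C)c(OC)c1COC1CCCCO1
F4 | step 4 | 3-methoxy-6-(methoxymethoxy)-4-methyl-2-[(tetrahydro-2H-pyran-2-yloxy)methyl]benzaldehyde | COCOc1cc(C)c(OC)c(COC2CCCCO2)c1C=O
F5 | step 4 | 2,6-dimethoxyphenyllithium | [Li]c1c(OC)cccc1OC
F6 | step 14 | dimethyl {1,2-bis[2-(2,6-dimethoxybenzoyl)-6-methoxy-3-(methoxymethoxy)-5-methylphenyl]-2-hydroxyethyl}phosphonate | COCOc1cc(C)c(OC)c(C(C(O)c2c(OC)c(C)cc(OCOC)c2C(=O)c2c(OC)cccc2OC)P(=O)(OC)OC)c1C(=O)c1c(OC)cccc1OC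
F7 | step 8 | (2,6-dimethoxyphenyl)[6-hydroxy-2-(hydroxymethyl)-3-methoxy-4-methylphenyl]methanone | Oc1cc(C)c(OC)c(CO)c1C(=O)c1c(OC)cccc1OC
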